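The target and its product in the second phase come from starting material meeting reagent, but the reagent starts on the other side of the interface.

starting material 0.088 M; reagent in the second phase 0.0968 M; protic impurity 0.0176 M; time 5.0 min; volume of the second phase over the first 1.0

* the target and product in the second phase together standing at 5.0 min, as a percentage of the starting material charged
* part of the starting material charged that has reacted at 5.0 min

- target is meant together with its product in the second phase
- in the second phase: reagent in the second phase, product in the second phase; everything else is in the first
- charges count per volume of the first phase; a concentration in a rate is the amount of a species over the volume of its own phase; every rate counts per litre of the first phase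
- run time (flask): 5.0 min

    reagent in the reaction phase ⇌ reagent in the second phase, rate k1*([reagent in the reaction phase] - [reagent in the second phase]/K1) per volume of the first phase (K1 = 1.8, k1 = 0.012 s⁻¹)
    starting material + reagent in the reaction phase → target (k2 = 12 L mol⁻¹ s⁻¹)
    target ⇌ product in the second phase, rate k3*([target] - [product in the second phase]/K3) per volume of the first phase (K3 = 2.0, k3 = 0.0077 s⁻¹)
    target → decomposed product (k4 = 0.022 s⁻¹)
    reagent in the reaction phase ⇌ dormant form (K5 = 0.46, k5 = 0.033 s⁻¹)
    starting material + protic impurity → quenched substrate (k6 = 2.9 L mol⁻¹ s⁻¹)

With nothing pushing back, crossing empties the second phase with a time constant 2.50 min, the partition ratio times the volume ratio over the transfer coefficient. At the charged concentrations, step 2 alone gives reagent in the reaction phase a half-life of 0.66 s, far shorter than that time. So I freeze [reagent in the reaction phase] near zero while starting material lasts, and crossing is the rate-limiting step. Step 6 alone gives starting material a half-life of 0.23 min, also shorter than the crossing time, so I book the whole impurity charge against starting material first.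

I fold this into one number, the supply ratio: reagent able to cross within the run over the starting material the impurity leaves, which comes to 1.19. On this reckoning, a ratio above one means the starting material is consumed before the run ends, and a ratio below one leaves some unreacted. This flask stands above one, so I expect a conversion of 100%. One number is not enough for the yield: it gives a ceiling, 80.0%, and the half-life of reaction-phase target by step 4 alone, 0.53 min, is shorter than the run. I commit to that ceiling and to no yield figure.

The forecast gives a yield of 15% and a conversion of 99%, holding that “what survives is mostly the part protected in the second phase”. Unlike my ceiling, it names a yield.

The simulation gives a yield of 14.8% and a conversion of >99.9%.

In this flask, the supply ratio of 1.19 goes with 0.032% of the starting material left at the asked time. The neighbouring flask, charged with 0.22 M of starting material, has a supply ratio of 0.414, below one. There I reckon the impurity plus the crossed reagent over the charge, 46.0%. That flask reaches a conversion of 45.9%, keeps 54.1% of its starting material, and holds a yield of 8.25%.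

(Its constants were set for the occasion; the flask was simulated.)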